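- The trap was to line the runs up by substrate charge, so I lined them up by reagent per substrate.

| flask | substrate | reagent | catalyst | added ligand | remark | time |
|---|---|---|---|---|---|---|
| west | 0.54 M | 0.84 M | 6.4 mM | 8 mM | run made earlier |  |
| south-west | 1.2 M | 0.84 M | 6.4 mM | 8 mM | run made earlier |  |
| east | 0.80 M | 0.84 M | 13 mM | 8 mM | run made earlier |  |
| flask | 0.80 M | 0.840 M | 6.4 mM | 8.0 mM |  | 6.0 d |

| run | time / d | target / % | substrate / % |
|---|---|---|---|
| west | 0.125 | 17 | 74 |
| west | 0.208 | 24 | 60 |
| west | 0.417 | 29 | 42 |
| west | 0.625 | 30 | 30 |
| west | 1.25 | 19 | 16 |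
| west | 2.08 | 15 | 8 |
| west | 4.00 | 4 | 3 |
| south-west | 0.125 | 12 | 75 |
| south-west | 0.208 | 21 | 65 |
| south-west | 0.417 | 25 | 53 |
| south-west | 0.625 | 19 | 46 |
| south-west | 1.25 | 17 | 38 |
| south-west | 2.08 | 8 | 32 |
| south-west | 4.00 | 3 | 32 |
| east | 0.125 | 18 | 75 |
| east | 0.333 | 26 | 51 |
| east | 0.625 | 29 | 38 |
| east | 1.67 | 17 | 23 |
| east | 4.00 | 1 | 8 |

(standard deviation of a reading: 1.5 percentage points)

- what may be going on: substrate + reagent <-> target; substrate + reagent <-> isomer of the product; target + catalyst <-> isomer of the product + catalyst; reagent -> decomposition product; catalyst + added ligand <-> idle complex; target -> over-reaction product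

1. time, not beyond 6.0 d, at which the flask holds most target
2. the amount of target, in percent of the substrate charged, at that time

- My quantity was 1.05 for the flask: the cover, charged [reagent] over charged [substrate].
- My bench rule was the limiting reagent. One substrate takes one reagent, so a run with a cover under one should stall with one minus the cover of its substrate left.
- The south-west run has a cover of 0.700. The rule gave 30.0 %, and its last reading was 32 %.
- The rule stops at a cover of one. The flask is past that border, with more reagent charged than substrate, so the rule promised it no stall and gave no peak.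
- For the peak I interpolated on the cover between two read peaks. The south-west run read 25 % at 0.417 d, and the west run, with a cover of 1.56, read 30 % at 0.625 d.
- The flask lies a fraction 0.409 of the way between them. That gave me 27.0 % at 0.502 d. I set the east run aside, since it held 13 mM of catalyst.
- The forecast said the flask “should lie between them”. It gave 28 % (25 % to 31 %) at 0.5 d (0.36 d to 0.72 d), a higher amount than mine.
- The flask gave 27.0 % at 0.523 d.

    substrate + reagent ⇌ target (K = 12.0 M⁻¹, k = 0.00149 M⁻¹ min⁻¹)
    substrate + reagent ⇌ isomer of the product (K = 3.57 M⁻¹, k = 9.29 × 10⁻⁴ M⁻¹ min⁻¹)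
    target + catalyst ⇌ isomer of the product + catalyst, rate k3*[catalyst]*[target] forward; the back reaction follows from the equilibrium constant (k = 0.189 M⁻¹ min⁻¹)
    reagent → decomposition product (k = 1.93 × 10⁻⁶ min⁻¹)
    catalyst + added ligand ⇌ idle complex, settled at all times (K = 234 M⁻¹)
    target → over-reaction product (k = 0.00116 min⁻¹)

- With the charges as they stood, the forward half-life of substrate into target was 0.38 d, close to the 0.40 d of target into isomer of the product. At 1.24 d the flask made target at 0.604 of the rate it used it, each step taken net, so it was already past its peak at 0.523 d. With its cover of 1.05, the flask held 5.7 % of its substrate at 6.00 d. A neighbour flask charged with 0.21 M of reagent has a cover of 0.262, so the rule gives 73.8 %, and it held 73.8 % of its substrate at 6.00 d.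

The numbers in the tables are calculated from invented constants; the scatter is artificial.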